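Target seems to breed target. In the violet flask the readings barely move up to 25.0 s, yet by 50.0 s target has drawn level with substrate, while the green flask, with a far smaller charge, stays flat within the scatter.

| flask | substrate | remark | time |
|---|---|---|---|
| green | 0.0072 M | run made earlier |  |
| violet | 0.84 M | run made earlier |  |
| south-west | 0.012 M |  | 3.0 min |
| east | 0.040 M |  | 3.0 min |
| north | 0.12 M |  | 3.0 min |
| north-east | 0.30 M |  | 3.0 min |
| south-east | 1.0 M |  | 3.0 min |

| run | time / s | target / % | substrate / % |
|---|---|---|---|
| green | 10.0 | 0 | 99.7 |
| green | 12.0 | 0.5 | 101.5 |
| green | 15.0 | 1.0 | 99.4 |
| green | 25.0 | 0.8 | 100.8 |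
| green | 40.0 | 1.8 | 100.0 |
| green | 60.0 | 1.1 | 99.3 |
| green | 90.0 | 0 | 100.7 |
| violet | 10.0 | 0.1 | 99.7 |
| violet | 15.0 | 0 | 99.0 |
| violet | 25.0 | 2.0 | 97.2 |
| violet | 40.0 | 20.3 | 80.0 |
| violet | 50.0 | 49.4 | 47.9 |
| violet | 80.0 | 85.9 | 2.6 |
| violet | 90.0 | 83.1 | 1.4 |

(each reading ± 1 percentage point)

- "hardly changes" means that all values lie within two and a half points (for a concentration: within two and a half percent of the largest)

* amount of target at the end, in percent of the substrate charged for south-west, east, north, north-east, south-east, in this order
* how the row runs (rises, then falls / hardly changes / falls all the way / falls, then rises / rises all the way)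

Two extreme flasks can be solved in the head. In the first there is no breeding, and a slow steady step feeds target in a straight line: the green readings, fitted through the origin, give 1.24 × 10⁻⁴ s⁻¹, so 2.24 % of the charge in 3.0 min. In the second, breeding (autocatalysis) rules, and the ratio of target to substrate grows exponentially; its climb in the violet flask between 25.0 s and 50.0 s gives a breeding constant of 0.186 M⁻¹ s⁻¹.

The reckoning here gives the flasks of the row both steps, and one quantity places each between the extremes: the growth number, the breeding constant times the charge times the elapsed time, which is 0.403 for south-west. Each bit of target fed in then grows for the time remaining, so while substrate stays near its charge, the amount formed is the straight-line amount times the mean of the growth curve, which is the exponential of the growth number, minus one, over the growth number. For south-west that mean is 1.23, so 2.76 % should have formed. Across the row the growth number climbs to 33.6 at south-east, so this reckoning puts south-west near the first extreme and south-east near the second. For south-east, the same ratio puts substrate under 2 percent of its charge at 1.00 min.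

The forecast differs from this reckoning at south-west. It gives 0.1 %, 0.3 %, 3 %, 72 % and 58 %, a row that rises, then falls, and it puts the fall on a loss of target: “The violet mass balance falls late”.

The flask gives 1.69 %, 2.60 %, 11.4 %, 72.7 % and 66.9 %, a row that rises, then falls.

    substrate → target (k = 1.07 × 10⁻⁴ s⁻¹)
    target ⇌ isomer of the product (K = 0.597, k = 0.00595 s⁻¹)
    substrate + target → 2 target (k = 0.180 M⁻¹ s⁻¹)

In south-west at the asked time, target 1.69 % and isomer of the product 0.545 % make 2.23 % formed, against the 2.76 % from a growth number of 0.403. In south-east, substrate passes under 2 percent of its charge at 1.09 min, against the reckoned 1.00 min. Target in south-east falls short of the charge through the loss of target to isomer of the product: south-east ends with 66.9 % of target, and the same flask without that loss ends with 100 %.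

The numbers in the tables come from a simulation on assumed constants.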